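The target is cut at its three aryl ester bonds into ring B, acylated twice as the dihydroxyquinone and once after reduction, and three copies of one epoxy acid. Everything rests on drawing that acid from D-gluconic acid locked as a butenolide: methoxide opens the 1,4-lactone at C1 and the liberated O4 alkoxide displaces a C5 mesylate, so one operation delivers the ester, the cis C2=C3 bond and the trans C4–C5 oxirane with inversion at C5. The step exploits that O4 sits on C4, cis across C2=C3 to C1 and vicinal to C5, so it serves first as lactone oxygen and then as oxirane oxygen. The precursor is the 6-deoxy-2,3-unsaturated 1,4-lactone carrying a mesylate on O5.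

Key step: step 4

Assumption: 4-(tert-butyldimethylsilyloxy)phenylboronic acid is taken as commercial; C4 and C5 of D-gluconic acid read (4S,5R) in the mesyl butenolide (same geometry, new CIP ranks) and (4S,5S) after inversion at C5; the four oxygen-bearing positions of ring B are equivalent, so any triester is the target constitution and acyl shifts cannot create an isomer of it.

Step 1
Reactants: 1 D-glucono-1,5-lactone
Product: 3 2,6-dibromo-2,6-dideoxy-D-mannono-1,4-lactone, via 3,5-di-O-acetyl dibromolactone 2 (not isolated)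
Conditions: 33% HBr in AcOH, rt; then MeOH, rt
Reagents that add atoms: hydrogen bromide, Br; acetic acid, CC(=O)O (acetyl groups of 2 only)
Why: Bromodeoxygenation of an aldonolactone with HBr in acetic acid: acetoxonium ions are opened by bromide at the primary C6 (C5 keeps its configuration) and at C2 with inversion (gluco to manno), the ring contracts to the 1,4-lactone with C3 to C5 untouched, and methanol then removes the acetates by transesterification.

Step 2
Reactants: 3 2,6-dibromo-2,6-dideoxy-D-mannono-1,4-lactone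
Product: 5 2,6-dideoxy-D-arabino-hexono-1,4-lactone, via 6-bromo-2,6-dideoxy lactone 4 (not isolated)
Conditions: H2 (1 atm), Pd/C (10% Pd), Et3N (2.2 equiv), EtOAc, rt
Reagents that add atoms: none
Why: Catalytic hydrogenolysis of both C–Br bonds over palladium with triethylamine as scavenger for hydrogen bromide (the activated C2 bromide first, the primary C6 bromide second); no stereocentre is formed and C3, C4 and C5 are not touched.

Step 3
Reactants: 5 2,6-dideoxy-D-arabino-hexono-1,4-lactone
Product: 7 (5S)-5-[(1R)-1-(methylsulfonyloxy)ethyl]furan-2(5H)-one, via 3,5-di-O-mesyl lactone 6 (not isolated)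
Conditions: MsCl (2.1 equiv), Et3N (3.1 equiv), CH2Cl2, −20 → 0 °C
Reagents that add atoms: methanesulfonyl chloride, CS(=O)(=O)Cl
Why: O-Sulfonylation of both secondary hydroxyls (retention at C3 and C5) is followed in the same flask by E1cB beta-elimination of the C3 mesylate, which lies beta to the lactone carbonyl, whereas the C5 mesylate has no such activation and stays; the amine charge of about three equivalents is used up as ammonium salts, so little free base is left to deprotonate C4 of the butenolide.

Step 4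
Reactants: 7 (5S)-5-[(1R)-1-(methylsulfonyloxy)ethyl]furan-2(5H)-one
Product: 9 methyl (2Z,4S,5S)-4,5-epoxyhex-2-enoate, via open-chain 4-hydroxy 5-mesylate ester 8 (not isolated)
Conditions: K2CO3 (1.2 equiv), dry MeOH, −20 → 0 °C; pH 7 phosphate quench
Reagents that add atoms: methanol, CO
Why: Methoxide generated by the carbonate adds to the lactone carbonyl C1 and the tetrahedral intermediate expels O4, which gives the Z-configured 4-oxido ester 8; O4 then attacks C5 from the face opposite the mesylate, and this irreversible closure drains the otherwise unfavourable lactone/hydroxy ester equilibrium. The closest known reaction type is the alkoxide-induced conversion of 5-O-sulfonyl aldono-1,4-lactones and their 2-enono analogues into 4,5-epoxy esters, that is transesterifying ring opening followed by a Williamson-type epoxide closure. The only ring closed is the oxirane, by 3-exo-tet displacement. The only new stereocentre, C5, is set by SN2 inversion of the (R)-mesylate carbon that stems from C5 of D-gluconic acid, while C4 stays (S) because its C–O bond is never broken, so the trans-(4S,5S) oxirane results. The step needs attack at the acyl carbon to win over deprotonation at C4 (E1cB loss of the mesylate or epimerisation) and over conjugate addition of methoxide at C3; the strained, unhindered butenolide carbonyl, the low methoxide concentration of cold carbonate and the fast intramolecular capture by the adjacent mesylate should secure this. The C2=C3 geometry needs no control, since it is the cis double bond of the five-membered ring and is not touched.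

Step 5
Reactants: 9 methyl (2Z,4S,5S)-4,5-epoxyhex-2-enoate
Product: 11 (2Z,4S,5S)-4,5-epoxyhex-2-enoic acid, via lithium carboxylate 10 (not isolated)
Conditions: LiOH·H2O (1.05 equiv), THF–H2O 3:1, 0 °C; then cold 10% aq. citric acid to pH 4, CH2Cl2 extraction at 0 °C, solution dried and used at once
Reagents that add atoms: lithium hydroxide, [Li+].[OH-]
Why: Saponification (BAc2) of the methyl ester with one equivalent of hydroxide at 0 °C, where the carboxylate is inert towards its own oxirane, followed by brief cold acidification into an organic layer so that acid-promoted lactonisation onto the oxirane should not set in; neither stereocentre nor the Z double bond is touched.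

Step 6
Reactants: 12 bromanilic acid
Product: 13 2,5-bis(benzyloxy)-3,6-dibromo-1,4-benzoquinone
Conditions: BnBr (2.5 equiv), Ag2O (1.2 equiv), MeCN, rt, dark
Reagents that add atoms: benzyl bromide, BrCc1ccccc1
Why: Silver-assisted O-alkylation of a vinylogous carboxylic acid: both acidic enol oxygens are benzylated (C-alkylation is excluded because the adjacent ring carbons carry bromine), which gives the bis(vinylogous benzyl ester).

Step 7
Reactants: 13 2,5-bis(benzyloxy)-3,6-dibromo-1,4-benzoquinone; 14 4-(tert-butyldimethylsilyloxy)phenylboronic acid (2.4 equiv)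
Product: 15 2,5-bis(benzyloxy)-3,6-bis[4-(tert-butyldimethylsilyloxy)phenyl]-1,4-benzoquinone
Conditions: Pd(PPh3)4 (5 mol %), K3PO4, 1,4-dioxane, 85 °C
Reagents that add atoms: none
Why: Twofold Suzuki–Miyaura coupling at the two vinylogous acyl bromide positions of the quinone, which add readily to zerovalent palladium; phosphate in dioxane should leave the aryl silyl ethers and the vinylogous esters intact.

Step 8
Reactants: 15 2,5-bis(benzyloxy)-3,6-bis[4-(tert-butyldimethylsilyloxy)phenyl]-1,4-benzoquinone
Product: 18 2,5-dihydroxy-3,6-bis[4-(tert-butyldimethylsilyloxy)phenyl]-1,4-benzoquinone, via dibenzyl hydroquinone 16 (not isolated), via leuco tetraol 17 (not isolated)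
Conditions: H2 (1 atm), Pd/C (10% Pd), EtOAc, rt; Ar purge, filtration (Celite); then O2 (1 atm), rt
Reagents that add atoms: none
Why: Hydrogenation reduces the quinone to hydroquinone 16 and then cleaves both benzyl ethers by hydrogenolysis under neutral conditions that spare the aryl silyl ethers, and the electron-rich leuco tetraol 17, once freed from catalyst and hydrogen, is autoxidised by dioxygen back to the quinone level, which unmasks the two enol hydroxyls while the other two ring oxygens stay locked as carbonyls.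

Step 9
Reactants: 18 2,5-dihydroxy-3,6-bis[4-(tert-butyldimethylsilyloxy)phenyl]-1,4-benzoquinone; 11 (2Z,4S,5S)-4,5-epoxyhex-2-enoic acid (2.2 equiv)
Product: 19 2,5-bis[(2Z,4S,5S)-4,5-epoxyhex-2-enoyloxy]-3,6-bis[4-(tert-butyldimethylsilyloxy)phenyl]-1,4-benzoquinone
Conditions: DIC (2.4 equiv), DMAP (0.1 equiv), CH2Cl2, −20 → 0 °C, argon; cold pH 6 phosphate wash, short silica plug
Reagents that add atoms: none
Why: Steglich esterification (O-acylisourea from the carbodiimide, acyl transfer through DMAP) of the two acidic enol hydroxyls of the dihydroxyquinone, a vinylogous carboxylic acid whose O-acylation to 2,5-bis(acyloxy)quinones is standard; the two carbonyl oxygens cannot be acylated, so exactly two acyl groups enter without statistical control, and low temperature with little DMAP guards the Z double bonds and the oxiranes.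

Step 10
Reactants: 19 2,5-bis[(2Z,4S,5S)-4,5-epoxyhex-2-enoyloxy]-3,6-bis[4-(tert-butyldimethylsilyloxy)phenyl]-1,4-benzoquinone
Product: 20 2,5-bis[(2Z,4S,5S)-4,5-epoxyhex-2-enoyloxy]-3,6-bis[4-(tert-butyldimethylsilyloxy)phenyl]benzene-1,4-diol
Conditions: Na2S2O4 (3 equiv), EtOAc–H2O 1:1, 0 °C, argon, 10 min
Reagents that add atoms: none
Why: Two-electron reduction of the quinone by dithionite in a two-phase system is fast at 0 °C and should be chemoselective over the enoates and oxiranes at short contact time; it turns the two carbonyl oxygens into phenols and the vinylogous anhydrides into ordinary aryl esters, and a 1,2-acyl shift to a neighbouring hydroxyl would only give a regioisomeric diester that converges on the same triester in step 11.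

Step 11
Reactants: 20 2,5-bis[(2Z,4S,5S)-4,5-epoxyhex-2-enoyloxy]-3,6-bis[4-(tert-butyldimethylsilyloxy)phenyl]benzene-1,4-diol; 11 (2Z,4S,5S)-4,5-epoxyhex-2-enoic acid (1.0 equiv)
Product: 21 2',3',5'-tris-O-[(2Z,4S,5S)-4,5-epoxyhex-2-enoyl]-4,4''-bis(tert-butyldimethylsilyloxy)-1,1':4',1''-terphenyl-2',3',5',6'-tetraol
Conditions: DIC (1.1 equiv), DMAP (0.1 equiv), CH2Cl2, −20 → 0 °C, argon
Reagents that add atoms: none
Why: Steglich esterification with one equivalent of acid acylates one of the two symmetry-equivalent phenols; since every triester of ring B is the same compound only the degree of acylation has to be held, which the limiting charge of acid does (the tetraester is removed by chromatography and unreacted 20 is recycled).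

Step 12
Reactants: 21 2',3',5'-tris-O-[(2Z,4S,5S)-4,5-epoxyhex-2-enoyl]-4,4''-bis(tert-butyldimethylsilyloxy)-1,1':4',1''-terphenyl-2',3',5',6'-tetraol
Product: 22 1,1':4',1''-terphenyl-2',3',4,4'',5',6'-hexaol 2',3',5'-tris[(2Z,4S,5S)-4,5-epoxyhex-2-enoate] (target)
Conditions: Bu4NF (2.2 equiv), AcOH (2.5 equiv), THF, 0 °C
Reagents that add atoms: none
Why: Fluoride-induced cleavage of the two aryl silyl ethers (Si–F bond formation) with acetic acid as buffer, so that neither free phenoxide nor basic fluoride attacks the aryl esters, the Z-enoates or the oxiranes.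

Compound list
1 | D-glucono-1,5-lactone, (3R,4S,5S,6R)-3,4,5-trihydroxy-6-(hydroxymethyl)oxan-2-one | OC[C@H]1OC(=O)[C@H](O)[C@@H](O)[C@@H]1O | starting material
2 | 3,5-di-O-acetyl-2,6-dibromo-2,6-dideoxy-D-mannono-1,4-lactone | O=C1O[C@H]([C@H](OC(C)=O)CBr)[C@H](OC(C)=O)[C@@H]1Br | intermediate (not isolated)
3 | 2,6-dibromo-2,6-dideoxy-D-mannono-1,4-lactone, (3S,4S,5R)-3-bromo-5-[(1S)-2-bromo-1-hydroxyethyl]-4-hydroxyoxolan-2-one | O=C1O[C@H]([C@H](O)CBr)[C@H](O)[C@@H]1Br | intermediate
4 | 6-bromo-2,6-dideoxy-D-arabino-hexono-1,4-lactone | BrC[C@@H](O)[C@H]1OC(=O)C[C@H]1O | intermediate (not isolated)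
5 | 2,6-dideoxy-D-arabino-hexono-1,4-lactone, (4R,5R)-4-hydroxy-5-[(1R)-1-hydroxyethyl]oxolan-2-one | C[C@@H](O)[C@H]1OC(=O)C[C@H]1O | intermediate
6 | 2,6-dideoxy-3,5-di-O-(methylsulfonyl)-D-arabino-hexono-1,4-lactone | C[C@@H](OS(C)(=O)=O)[C@H]1OC(=O)C[C@H]1OS(C)(=O)=O | intermediate (not isolated)
7 | (5S)-5-[(1R)-1-(methylsulfonyloxy)ethyl]furan-2(5H)-one | C[C@@H](OS(C)(=O)=O)[C@H]1OC(=O)C=C1 | intermediate
8 | methyl (2Z,4S,5R)-4-hydroxy-5-(methylsulfonyloxy)hex-2-enoate (reacts as its potassium alkoxide) | C[C@@H](OS(C)(=O)=O)[C@@H](O)/C=C\C(=O)OC | intermediate (not isolated)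
9 | methyl (2Z,4S,5S)-4,5-epoxyhex-2-enoate, methyl (2Z)-3-[(2S,3S)-3-methyloxiran-2-yl]prop-2-enoate | C[C@@H]1O[C@H]1/C=C\C(=O)OC | intermediate
10 | lithium (2Z,4S,5S)-4,5-epoxyhex-2-enoate | C[C@@H]1O[C@H]1/C=C\C(=O)[O-].[Li+] | intermediate (not isolated)
11 | (2Z,4S,5S)-4,5-epoxyhex-2-enoic acid | C[C@@H]1O[C@H]1/C=C\C(=O)O | intermediate
12 | bromanilic acid, 2,5-dibromo-3,6-dihydroxy-1,4-benzoquinone | OC1=C(Br)C(=O)C(O)=C(Br)C1=O | starting material
13 | 2,5-bis(benzyloxy)-3,6-dibromo-1,4-benzoquinone | O=C1C(Br)=C(OCc2ccccc2)C(=O)C(Br)=C1OCc1ccccc1 | intermediate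
14 | 4-(tert-butyldimethylsilyloxy)phenylboronic acid | CC(C)(C)[Si](C)(C)Oc1ccc(B(O)O)cc1 | starting material
15 | 2,5-bis(benzyloxy)-3,6-bis[4-(tert-butyldimethylsilyloxy)phenyl]-1,4-benzoquinone | O=C1C(c2ccc(O[Si](C)(C)C(C)(C)C)cc2)=C(OCc2ccccc2)C(=O)C(c2ccc(O[Si](C)(C)C(C)(C)C)cc2)=C1OCc1ccccc1 | intermediate
16 | 2,5-bis(benzyloxy)-3,6-bis[4-(tert-butyldimethylsilyloxy)phenyl]benzene-1,4-diol | Oc1c(OCc2ccccc2)c(-c2ccc(O[Si](C)(C)C(C)(C)C)cc2)c(O)c(OCc2ccccc2)c1-c1ccc(O[Si](C)(C)C(C)(C)C)cc1 | intermediate (not isolated)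
17 | 3,6-bis[4-(tert-butyldimethylsilyloxy)phenyl]benzene-1,2,4,5-tetraol | Oc1c(O)c(-c2ccc(O[Si](C)(C)C(C)(C)C)cc2)c(O)c(O)c1-c1ccc(O[Si](C)(C)C(C)(C)C)cc1 | intermediate (not isolated)
18 | 2,5-dihydroxy-3,6-bis[4-(tert-butyldimethylsilyloxy)phenyl]-1,4-benzoquinone | O=C1C(O)=C(c2ccc(O[Si](C)(C)C(C)(C)C)cc2)C(=O)C(O)=C1c1ccc(O[Si](C)(C)C(C)(C)C)cc1 | intermediate
19 | 2,5-bis[(2Z,4S,5S)-4,5-epoxyhex-2-enoyloxy]-3,6-bis[4-(tert-butyldimethylsilyloxy)phenyl]-1,4-benzoquinone | O=C1C(OC(=O)/C=C\[C@@H]2O[C@H]2C)=C(c2ccc(O[Si](C)(C)C(C)(C)C)cc2)C(=O)C(OC(=O)/C=C\[C@@H]2O[C@H]2C)=C1c1ccc(O[Si](C)(C)C(C)(C)C)cc1 | intermediate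
20 | 2,5-bis[(2Z,4S,5S)-4,5-epoxyhex-2-enoyloxy]-3,6-bis[4-(tert-butyldimethylsilyloxy)phenyl]benzene-1,4-diol | Oc1c(OC(=O)/C=C\[C@@H]2O[C@H]2C)c(-c2ccc(O[Si](C)(C)C(C)(C)C)cc2)c(O)c(OC(=O)/C=C\[C@@H]2O[C@H]2C)c1-c1ccc(O[Si](C)(C)C(C)(C)C)cc1 | intermediate
21 | 2',3',5'-tris-O-[(2Z,4S,5S)-4,5-epoxyhex-2-enoyl]-4,4''-bis(tert-butyldimethylsilyloxy)-1,1':4',1''-terphenyl-2',3',5',6'-tetraol | C[C@@H]1O[C@H]1/C=C\C(=O)Oc1c(OC(=O)/C=C\[C@@H]2O[C@H]2C)c(-c2ccc(O[Si](C)(C)C(C)(C)C)cc2)c(OC(=O)/C=C\[C@@H]2O[C@H]2C)c(O)c1-c1ccc(O[Si](C)(C)C(C)(C)C)cc1 | intermediate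
22 | 1,1':4',1''-terphenyl-2',3',4,4'',5',6'-hexaol 2',3',5'-tris[(2Z,4S,5S)-4,5-epoxyhex-2-enoate] | C[C@@H]1O[C@H]1/C=C\C(=O)Oc1c(OC(=O)/C=C\[C@@H]2O[C@H]2C)c(-c2ccc(O)cc2)c(OC(=O)/C=C\[C@@H]2O[C@H]2C)c(O)c1-c1ccc(O)cc1 | target

Total step count: 12. Longest linear sequence: 9 steps (steps 1 to 5 and 9 to 12); the ring B branch (steps 6 to 8) joins at step 9.

Steps most likely to fail

Step 4. Deprotonation at C4 of the butenolide, with E1cB loss of the mesylate or epimerisation, and conjugate addition of methoxide at C3 may outrun attack at the carbonyl. The fallback takes the carbonyl out before any base is applied. It sets out from 7, which would be reduced with iBu2AlH (CH2Cl2, −78 → −40 °C) to (2Z,4S,5R)-5-(methylsulfonyloxy)hex-2-ene-1,4-diol F1. Its C4 alkoxide would close the oxirane with K2CO3 in MeOH at 0 °C to give (2Z,4S,5S)-4,5-epoxyhex-2-en-1-ol F2. Oxidation with TEMPO/PhI(OAc)2 to (2Z,4S,5S)-4,5-epoxyhex-2-enal F3 and then with NaClO2/NaH2PO4/2-methyl-2-butene would give acid 11, where the route is rejoined; 9 and step 5 are bypassed.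

Step 9. The carbodiimide may be consumed by the acidic enol hydroxyls of the quinone in place of the carboxylic acid, the free epoxy acid may lactonise onto its own oxirane while it waits for activation, and reversible addition of DMAP to the activated enoyl species may isomerise Z to E. The fallback takes both the free acid and the carbodiimide out of the step. It sets out from 10: the hydrolysate of 9 would be freeze-dried to the lithium salt and treated with 2,4,6-trichlorobenzoyl chloride (THF, 0 °C) to give (2Z,4S,5S)-4,5-epoxyhex-2-enoic 2,4,6-trichlorobenzoic anhydride F4. This preformed mixed anhydride would acylate the two enol hydroxyls of 18 with Et3N and a trace of DMAP (Yamaguchi esterification) and give 19, where the route is rejoined; the same anhydride can serve in step 11.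

Step 11. The two hydroxyls of 20 are not differentiated, so under- and over-acylation compete with formation of the triester and material is lost to the tetraester. The fallback sets one ring B oxygen apart before any acid is attached and bypasses 18 to 21. It sets out from 15, which would be reduced with aqueous Na2S2O4 to hydroquinone 16, isolated in this case. One silylation (TBSCl 1.0 equiv, imidazole, DMF, 0 °C; unreacted 16 is recycled) would give 2,5-bis(benzyloxy)-4-(tert-butyldimethylsilyloxy)-3,6-bis[4-(tert-butyldimethylsilyloxy)phenyl]phenol F5. Hydrogenolysis (H2, Pd/C, EtOAc) would give 5-(tert-butyldimethylsilyloxy)-3,6-bis[4-(tert-butyldimethylsilyloxy)phenyl]benzene-1,2,4-triol F6. Esterification of all three hydroxyls with 11 (DIC, DMAP) would give the tris-silylated triester F7, and the buffered fluoride of step 12 would then remove all three silyl groups and give 22.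

Further compounds
F1 | step 4 | (2Z,4S,5R)-5-(methylsulfonyloxy)hex-2-ene-1,4-diol | C[C@@H](OS(C)(=O)=O)[C@@H](O)/C=C\CO
F2 | step 4 | (2Z,4S,5S)-4,5-epoxyhex-2-en-1-ol | C[C@@H]1O[C@H]1/C=C\CO
F3 | step 4 | (2Z,4S,5S)-4,5-epoxyhex-2-enal | C[C@@H]1O[C@H]1/C=C\C=O
F4 | step 9 | (2Z,4S,5S)-4,5-epoxyhex-2-enoic 2,4,6-trichlorobenzoic anhydride | C[C@@H]1O[C@H]1/C=C\C(=O)OC(=O)c1c(Cl)cc(Cl)cc1Cl
F5 | step 11 | 2,5-bis(benzyloxy)-4-(tert-butyldimethylsilyloxy)-3,6-bis[4-(tert-butyldimethylsilyloxy)phenyl]phenol | Oc1c(OCc2ccccc2)c(-c2ccc(O[Si](C)(C)C(C)(C)C)cc2)c(O[Si](C)(C)C(C)(C)C)c(OCc2ccccc2)c1-c1ccc(O[Si](C)(C)C(C)(C)C)cc1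
F6 | step 11 | 5-(tert-butyldimethylsilyloxy)-3,6-bis[4-(tert-butyldimethylsilyloxy)phenyl]benzene-1,2,4-triol | Oc1c(O)c(-c2ccc(O[Si](C)(C)C(C)(C)C)cc2)c(O[Si](C)(C)C(C)(C)C)c(O)c1-c1ccc(O[Si](C)(C)C(C)(C)C)cc1
F7 | step 11 | 2',3',5'-tris-O-[(2Z,4S,5S)-4,5-epoxyhex-2-enoyl]-4,4'',6'-tris(tert-butyldimethylsilyloxy)-1,1':4',1''-terphenyl-2',3',5'-triol | C[C@@H]1O[C@H]1/C=C\C(=O)Oc1c(OC(=O)/C=C\[C@@H]2O[C@H]2C)c(-c2ccc(O[Si](C)(C)C(C)(C)C)cc2)c(OC(=O)/C=C\[C@@H]2O[C@H]2C)c(O[Si](C)(C)C(C)(C)C)c1-c1ccc(O[Si](C)(C)C(C)(C)C)cc1
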